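The carbocycle C4a–C5–C6–C7–C8–C8a, which carries N1 on C8a, C4 on C4a and the phenylpentyl chain on C5, is cut into a 1-carbamoylbutadiene and an enal. One amine-catalysed Diels–Alder reaction joins C5–C6 and C4a–C8a, closes that ring and fixes C5, the only stereocentre of the target. C4a and C8a are disposable because they end up sp2 in the pyridine. The precursors are (E)-8-phenyloct-2-enal and benzyl buta-1,3-dienylcarbamate; the benzyl carbamate later falls in the same hydrogenation that saturates C7=C8 and starts pyridine-ring formation on a methoxyacetone-derived diketone.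

Key step: step 4

Remark: atom numbers are those of the target's quinoline skeleton (N1, C2, C3, C4, C4a, C5 to C8, C8a); it is assumed that the side-chain centres made in step 6 and the ring-fusion centres C4a and C8a may be carried as mixtures, since all of them are planarised before the end.

Step 1
Reactants: 1 6-phenylhexan-1-ol
Product: 2 6-phenylhexanal
Conditions: TEMPO (10 mol %), PhI(OAc)2 (1.1 equiv), CH2Cl2, rt
Reagents that add atoms: none
Why: Nitroxyl-catalysed alcohol oxidation (oxoammonium cycle) should stop at the aldehyde and leave the remote phenyl ring untouched.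

Step 2
Reactants: 2 6-phenylhexanal; 3 (triphenylphosphoranylidene)acetaldehyde
Product: 4 (2E)-8-phenyloct-2-enal
Conditions: toluene, 80 °C, 1.1 equiv of 3
Reagents that add atoms: none
Why: Wittig reaction with a stabilised ylide is expected to give the (E)-enal, and the near-stoichiometric charge of 3 limits a second homologation.

Step 3
Reactants: 5 (2E)-penta-2,4-dienoic acid; 6 benzyl alcohol
Product: 9 benzyl N-[(1E)-buta-1,3-dien-1-yl]carbamate, via dienoyl azide 7 (not isolated), via dienyl isocyanate 8 (not isolated)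
Conditions: DPPA, Et3N, toluene, 0 °C to rt; then 6, 4-tert-butylcatechol (cat.), 100 °C
Reagents that add atoms: diphenylphosphoryl azide, [N-]=[N+]=NP(=O)(Oc1ccccc1)Oc1ccccc1
Why: Curtius rearrangement moves the (E)-dienyl group to nitrogen with retention of its geometry, and benzyl alcohol traps the isocyanate as the carbamate while the inhibitor holds back diene polymerisation.

Step 4
Reactants: 4 (2E)-8-phenyloct-2-enal; 9 benzyl N-[(1E)-buta-1,3-dien-1-yl]carbamate (1.5 equiv)
Product: 10 benzyl N-[(1R,5R,6S)-6-formyl-5-(5-phenylpentyl)cyclohex-2-en-1-yl]carbamate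
Conditions: (5R)-5-benzyl-2,2,3-trimethylimidazolidin-4-one hydrochloride (20 mol %), MeCN/H2O 95:5, 0 °C
Reagents that add atoms: none
Why: The secondary amine condenses with 4 to a catalyst-bound (E)-iminium ion of lowered LUMO energy, 9 adds to it in a concerted but asynchronous [4+2] cycloaddition in which its unsubstituted terminus bonds to the β-carbon (C5–C6) and its nitrogen-bearing terminus to the α-carbon (C4a–C8a), and hydrolysis of the adduct iminium ion by the water present releases 10 and the catalyst. The closest known reaction type is the imidazolidinone-catalysed enantioselective Diels–Alder reaction of enals with 1-acyloxy- and 1-carbamoylbutadienes. The carbocycle closes by this intermolecular suprafacial–suprafacial cycloaddition, both ring bonds being made in the one step. C5 is set by the catalyst: the benzyl group of the (5R)-imidazolidinone (D-phenylalanine series) covers one face of the iminium ion, so the diene should meet the β-carbon on the face where, seen from the diene, the α-carbon, the chain and H follow one another anticlockwise, which is R at C5; C4a follows from the (E)-geometry of the enal (formyl trans to the chain) and C8a from the (E)-geometry of the diene and endo approach (carbamate cis to formyl). The step needs enantiofacial control at C5 and ortho regiochemistry: the first rests on the face shielding just described, the second on the nitrogen donor, which makes the far diene terminus the most nucleophilic position and pairs it with the electrophilic β-carbon. Endo/exo leakage or epimerisation next to the formyl group would not matter, since both isomers arise from the same enal face and C4a and C8a become sp2 later.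

Step 5
Reactants: 11 methoxyacetone
Product: 12 (1Z)-1-methoxy-2-(trimethylsilyloxy)prop-1-ene
Conditions: TMSCl, Et3N, DMF, 80 °C; pentane extraction, fractional distillation
Reagents that add atoms: chlorotrimethylsilane, C[Si](C)(C)Cl
Why: Silyl enol ether formation under equilibrating conditions should favour the more substituted enol ether on the methoxy-bearing carbon, which is also the more acidic site, and its regioisomeric purity can be checked before the cycloadduct is committed (the alkene geometry is immaterial).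

Step 6
Reactants: 10 benzyl N-[(1R,5R,6S)-6-formyl-5-(5-phenylpentyl)cyclohex-2-en-1-yl]carbamate; 12 (1Z)-1-methoxy-2-(trimethylsilyloxy)prop-1-ene
Product: 14 benzyl N-[(1R,5R,6S)-6-(1-hydroxy-2-methoxy-3-oxobutyl)-5-(5-phenylpentyl)cyclohex-2-en-1-yl]carbamate, via silyl ether 13 (not isolated)
Conditions: Sc(OTf)3 (10 mol %), CH2Cl2, −78 to −20 °C; then 1 M HCl, THF, 0 °C
Reagents that add atoms: none
Why: In this Mukaiyama aldol addition the Lewis acid activates the aldehyde and the enol silane attacks through its methoxy-bearing carbon, so C4–C3 forms with the oxygen pattern in place, and the two new side-chain centres need no control because both become sp2.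

Step 7
Reactants: 14 benzyl N-[(1R,5R,6S)-6-(1-hydroxy-2-methoxy-3-oxobutyl)-5-(5-phenylpentyl)cyclohex-2-en-1-yl]carbamate
Product: 15 benzyl N-[(1R,5R,6S)-6-(2-methoxy-3-oxobutanoyl)-5-(5-phenylpentyl)cyclohex-2-en-1-yl]carbamate
Conditions: Dess–Martin periodinane, CH2Cl2, rt
Reagents that add atoms: none
Why: Dess–Martin oxidation of a β-hydroxy ketone should give the 1,3-diketone under near-neutral conditions that spare the carbamate, the alkene and C5.

Step 8
Reactants: 15 benzyl N-[(1R,5R,6S)-6-(2-methoxy-3-oxobutanoyl)-5-(5-phenylpentyl)cyclohex-2-en-1-yl]carbamate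
Product: 17 (4aS,5R,8aR)-3-methoxy-2-methyl-5-(5-phenylpentyl)-4a,5,6,7,8,8a-hexahydroquinolin-4(1H)-one, via amino diketone 16 (not isolated)
Conditions: H2 (1 atm), Pd/C (10 wt % Pd), EtOAc, rt; filter; AcOH (cat.), 40 °C
Reagents that add atoms: none
Why: Catalytic hydrogenation saturates C7=C8 and hydrogenolyses the benzyl carbamate, and the freed amine on C8a should condense with the acetyl carbonyl (6-exo-trig addition then dehydration, the only ring size within reach) to a vinylogous amide whose conjugated double bond resists further reduction.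

Step 9
Reactants: 17 (4aS,5R,8aR)-3-methoxy-2-methyl-5-(5-phenylpentyl)-4a,5,6,7,8,8a-hexahydroquinolin-4(1H)-one
Product: 19 (4aS,5R,8aR)-3,4-dimethoxy-2-methyl-5-(5-phenylpentyl)-4a,5,6,7,8,8a-hexahydroquinoline, via iminium tetrafluoroborate 18 (not isolated)
Conditions: Me3OBF4 (1.1 equiv), CH2Cl2, 0 °C to rt; then cold sat. aq. NaHCO3
Reagents that add atoms: trimethyloxonium tetrafluoroborate, C[O+](C)C.F[B-](F)(F)F
Why: O-Alkylation of a vinylogous amide by a hard oxonium salt should place the methyl group on the carbonyl oxygen, because only that site gives a fully conjugated alkoxy-iminium ion, and bicarbonate then frees the neutral 1-azadiene.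

Step 10
Reactants: 19 (4aS,5R,8aR)-3,4-dimethoxy-2-methyl-5-(5-phenylpentyl)-4a,5,6,7,8,8a-hexahydroquinoline
Product: 20 (5R)-3,4-dimethoxy-2-methyl-5-(5-phenylpentyl)-5,6,7,8-tetrahydroquinoline
Conditions: DDQ (1.05 equiv), CH2Cl2, 0 °C to rt
Reagents that add atoms: none
Why: In this dehydrogenative aromatisation of a dihydropyridine, hydride loss from C4a (allylic to the bis-enol ether) and proton loss from C8a should give the pyridine, the gain in aromaticity steering the proton loss to C8a and away from C5, so the C5 centre is untouched.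

Step 11
Reactants: 20 (5R)-3,4-dimethoxy-2-methyl-5-(5-phenylpentyl)-5,6,7,8-tetrahydroquinoline
Product: 21 (5R)-3,4-dimethoxy-2-methyl-5-(5-phenylpentyl)-5,6,7,8-tetrahydroquinoline 1-oxide
Conditions: mCPBA (1.2 equiv), CH2Cl2, 0 °C to rt
Reagents that add atoms: 3-chloroperoxybenzoic acid, OOC(=O)c1cccc(Cl)c1
Why: Peracid N-oxidation of an electron-rich 2,6-dialkylpyridine is a standard reaction that should touch neither the C5–H bond nor the remote phenyl ring.

Compound list

1 | 6-phenylhexan-1-ol | OCCCCCCc1ccccc1 | starting material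
2 | 6-phenylhexanal | O=CCCCCCc1ccccc1 | intermediate
3 | (triphenylphosphoranylidene)acetaldehyde | O=CC=P(c1ccccc1)(c1ccccc1)c1ccccc1 | starting material
4 | (2E)-8-phenyloct-2-enal | O=C/C=C/CCCCCc1ccccc1 | intermediate
5 | (2E)-penta-2,4-dienoic acid | C=C/C=C/C(O)=O | starting material
6 | benzyl alcohol | OCc1ccccc1 | starting material
7 | (2E)-penta-2,4-dienoyl azide | C=C/C=C/C(=O)N=[N+]=[N-] | intermediate
8 | (1E)-1-isocyanatobuta-1,3-diene | C=C/C=C/N=C=O | intermediate
9 | benzyl N-[(1E)-buta-1,3-dien-1-yl]carbamate | C=C/C=C/NC(=O)OCc1ccccc1 | intermediate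
10 | benzyl N-[(1R,5R,6S)-6-formyl-5-(5-phenylpentyl)cyclohex-2-en-1-yl]carbamate | O=C[C@H]1[C@H](CCCCCc2ccccc2)CC=C[C@H]1NC(=O)OCc1ccccc1 | intermediate
11 | methoxyacetone | COCC(C)=O | starting material
12 | (1Z)-1-methoxy-2-(trimethylsilyloxy)prop-1-ene | CO/C=C(/C)O[Si](C)(C)C | intermediate
13 | benzyl N-[(1R,5R,6S)-6-[2-methoxy-3-oxo-1-(trimethylsilyloxy)butyl]-5-(5-phenylpentyl)cyclohex-2-en-1-yl]carbamate (side-chain epimers) | CC(=O)C(OC)C(O[Si](C)(C)C)[C@H]1[C@H](CCCCCc2ccccc2)CC=C[C@H]1NC(=O)OCc1ccccc1 | intermediate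
14 | benzyl N-[(1R,5R,6S)-6-(1-hydroxy-2-methoxy-3-oxobutyl)-5-(5-phenylpentyl)cyclohex-2-en-1-yl]carbamate (side-chain epimers) | CC(=O)C(OC)C(O)[C@H]1[C@H](CCCCCc2ccccc2)CC=C[C@H]1NC(=O)OCc1ccccc1 | intermediate
15 | benzyl N-[(1R,5R,6S)-6-(2-methoxy-3-oxobutanoyl)-5-(5-phenylpentyl)cyclohex-2-en-1-yl]carbamate | CC(=O)C(OC)C(=O)[C@H]1[C@H](CCCCCc2ccccc2)CC=C[C@H]1NC(=O)OCc1ccccc1 | intermediate
16 | 1-[(1S,2R,6R)-2-amino-6-(5-phenylpentyl)cyclohexyl]-2-methoxybutane-1,3-dione | CC(=O)C(OC)C(=O)[C@H]1[C@H](CCCCCc2ccccc2)CCC[C@H]1N | intermediate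
17 | (4aS,5R,8aR)-3-methoxy-2-methyl-5-(5-phenylpentyl)-4a,5,6,7,8,8a-hexahydroquinolin-4(1H)-one | O=C1C(OC)=C(C)N[C@@H]2CCC[C@@H](CCCCCc3ccccc3)[C@H]12 | intermediate
18 | (4aS,5R,8aR)-3,4-dimethoxy-2-methyl-5-(5-phenylpentyl)-4a,5,6,7,8,8a-hexahydroquinolin-1-ium tetrafluoroborate | COC1=C(OC)C(C)=[NH+][C@@H]2CCC[C@@H](CCCCCc3ccccc3)[C@H]12.F[B-](F)(F)F | intermediate
19 | (4aS,5R,8aR)-3,4-dimethoxy-2-methyl-5-(5-phenylpentyl)-4a,5,6,7,8,8a-hexahydroquinoline | COC1=C(OC)C(C)=N[C@@H]2CCC[C@@H](CCCCCc3ccccc3)[C@H]12 | intermediate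
20 | (5R)-3,4-dimethoxy-2-methyl-5-(5-phenylpentyl)-5,6,7,8-tetrahydroquinoline | COc1c(OC)c(C)nc2c1[C@H](CCCCCc1ccccc1)CCC2 | intermediate
21 | (5R)-3,4-dimethoxy-2-methyl-5-(5-phenylpentyl)-5,6,7,8-tetrahydroquinoline 1-oxide | COc1c(OC)c(C)[n+]([O-])c2c1[C@H](CCCCCc1ccccc1)CCC2 | target

Total step count: 11. Longest linear sequence: 9 steps (steps 1, 2, 4, 6, 7, 8, 9, 10 and 11, from 6-phenylhexan-1-ol).

Steps most likely to fail

Step 4. The cycloaddition of a β-alkyl enal with an acyclic diene may be slow under iminium catalysis, the dienyl carbamate may hydrolyse or polymerise in the acidic aqueous medium, and facial discrimination may be incomplete. The fallback keeps the same two ring bonds but uses a chelating dienophile and a chiral Lewis acid; it sets out from 2 and 9 and comes back at 10. Horner–Wadsworth–Emmons olefination of 2 with diethyl [2-oxo-2-(2-oxo-1,3-oxazolidin-3-yl)ethyl]phosphonate (LiCl, iPr2NEt, MeCN) should give 3-[(2E)-8-phenyloct-2-enoyl]-1,3-oxazolidin-2-one F1. Its Diels–Alder reaction with 9 is run under Cu(SbF6)2 and 2,2'-(propane-2,2-diyl)bis(4-tert-butyl-4,5-dihydro-1,3-oxazole) in CH2Cl2 at low temperature. The ligand antipode is the one that leaves the Cα re face of the square-planar chelate open, expected to be the (S,S) ligand. This should give benzyl N-[(1R,5R,6S)-6-(2-oxo-1,3-oxazolidine-3-carbonyl)-5-(5-phenylpentyl)cyclohex-2-en-1-yl]carbamate F2. LiBH4 in THF/MeOH reduces the imide to benzyl N-[(1R,5R,6S)-6-(hydroxymethyl)-5-(5-phenylpentyl)cyclohex-2-en-1-yl]carbamate F3, and Dess–Martin oxidation returns 10.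

Step 6. The enol silane may react through the wrong carbon if it is not regiochemically pure, addition to the doubly flanked aldehyde may be slow, and the β-carbamate may be lost by elimination. The fallback builds the diketone in the other order, so that regiochemistry is fixed by connectivity; it sets out from 10 and comes back at 15. Addition of (methoxymethyl)lithium (from Bu3SnCH2OMe and nBuLi, THF, −78 °C, excess to cover the N–H) should give benzyl N-[(1R,5R,6S)-6-(1-hydroxy-2-methoxyethyl)-5-(5-phenylpentyl)cyclohex-2-en-1-yl]carbamate F4. Dess–Martin oxidation gives benzyl N-[(1R,5R,6S)-6-(methoxyacetyl)-5-(5-phenylpentyl)cyclohex-2-en-1-yl]carbamate F5. C-Acetylation under soft enolisation (MgBr2·OEt2, iPr2NEt, 1-acetyl-1H-benzotriazole, CH2Cl2), which enolises the methoxymethylene group and not the hindered ring methine, then gives 15.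

Step 9. Alkylation may go to nitrogen instead of oxygen, or the alkoxy-iminium ion may hydrolyse back to the vinylogous amide during work-up. The fallback aromatises first and installs the C4 methoxy group by substitution; it sets out from 17 and comes back at 21. Dehydrogenation with DDQ in dioxane should give (5R)-3-methoxy-2-methyl-5-(5-phenylpentyl)-5,6,7,8-tetrahydroquinolin-4(1H)-one F6. POCl3 at 90 °C converts it into (5R)-4-chloro-3-methoxy-2-methyl-5-(5-phenylpentyl)-5,6,7,8-tetrahydroquinoline F7. mCPBA gives (5R)-4-chloro-3-methoxy-2-methyl-5-(5-phenylpentyl)-5,6,7,8-tetrahydroquinoline 1-oxide F8. Nucleophilic aromatic substitution with NaOMe in MeOH at reflux, activated by the N-oxide, then gives 21.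

Further compounds

F1 | step 4 | 3-[(2E)-8-phenyloct-2-enoyl]-1,3-oxazolidin-2-one | O=C(/C=C/CCCCCc1ccccc1)N1CCOC1=O
F2 | step 4 | benzyl N-[(1R,5R,6S)-6-(2-oxo-1,3-oxazolidine-3-carbonyl)-5-(5-phenylpentyl)cyclohex-2-en-1-yl]carbamate | O=C([C@H]1[C@H](CCCCCc2ccccc2)CC=C[C@H]1NC(=O)OCc1ccccc1)N3CCOC3=O
F3 | step 4 | benzyl N-[(1R,5R,6S)-6-(hydroxymethyl)-5-(5-phenylpentyl)cyclohex-2-en-1-yl]carbamate | OC[C@H]1[C@H](CCCCCc2ccccc2)CC=C[C@H]1NC(=O)OCc1ccccc1
F4 | step 6 | benzyl N-[(1R,5R,6S)-6-(1-hydroxy-2-methoxyethyl)-5-(5-phenylpentyl)cyclohex-2-en-1-yl]carbamate | COCC(O)[C@H]1[C@H](CCCCCc2ccccc2)CC=C[C@H]1NC(=O)OCc1ccccc1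
F5 | step 6 | benzyl N-[(1R,5R,6S)-6-(methoxyacetyl)-5-(5-phenylpentyl)cyclohex-2-en-1-yl]carbamate | COCC(=O)[C@H]1[C@H](CCCCCc2ccccc2)CC=C[C@H]1NC(=O)OCc1ccccc1
F6 | step 9 | (5R)-3-methoxy-2-methyl-5-(5-phenylpentyl)-5,6,7,8-tetrahydroquinolin-4(1H)-one | COc1c(C)[nH]c2c(c1=O)[C@H](CCCCCc1ccccc1)CCC2
F7 | step 9 | (5R)-4-chloro-3-methoxy-2-methyl-5-(5-phenylpentyl)-5,6,7,8-tetrahydroquinoline | Clc1c(OC)c(C)nc2c1[C@H](CCCCCc1ccccc1)CCC2
F8 | step 9 | (5R)-4-chloro-3-methoxy-2-methyl-5-(5-phenylpentyl)-5,6,7,8-tetrahydroquinoline 1-oxide | Clc1c(OC)c(C)[n+]([O-])c2c1[C@H](CCCCCc1ccccc1)CCC2
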